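## Retrosynthetic overview

1. All four stereocentres are bought as two molecules of (–)-epigallocatechin 1. No ring of the target is built; the only new skeletal bond is the C2'–C2' biaryl bond between the two B rings.
2. Key disconnection (biaryl bond): anodic oxidation of 1 gives ortho-quinone 2, which dimerises to trione 3; this is trapped as the hydrated hemiketal 4, in which a temporary dihydrofuran ring closes.
3. Last disconnection: two-electron reduction of 4 re-aromatises ring B', reopens the temporary ring and converts the sp3 ring-fusion carbon into the biaryl axis of theasinensin C 5.

Assumption: the SMILES carries no descriptor for the biaryl axis; theasinensin C is taken as the (R)-atropisomer (the (S)-atropisomer is theasinensin E), and the route aims at (R).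

## Route

Step 1
Reactants: 1 (–)-epigallocatechin (two molecules)
Product: 4 dehydrotheasinensin C (hydrated hemiketal form), via epigallocatechin ortho-quinone 2 (not isolated), via dehydrotheasinensin C keto form 3 (not isolated)
Conditions: carbon felt anode, Pt cathode, divided cell (Nafion 117), +0.50 V vs Ag/AgCl, 2.0 F per mol of 1, 10 mM 1 in 0.1 M NaH2PO4/H3PO4 (pH 3.0), H2O, 5 °C, Ar; then Diaion HP-20 (0.1% TFA in H2O → MeOH), freeze-dry
Reagents that add atoms: water (O)
Why: Proposed new method: anodic dehydrodimerisation of an unprotected pyrogallol-type flavan-3-ol — at +0.50 V only the ring B pyrogallol of 1 (first wave estimated near +0.3–0.4 V at pH 3, ring A near +0.9 V) loses 2 e−/2 H+ to give hydroxy-ortho-quinone 2; two molecules of 2 stack ring B on ring B in the diffusion layer and join C2'–C2' by Michael addition of the enolic C2' of one to C2' of the other; the resulting trione 3 is trapped by the neighbouring 3'-OH (hemiketal) and by water (hydrate) as 4, which is no longer a planar quinone and resists further coupling; the new sp3 ring-fusion centres are set cis by the tether and facially by the (2R,3R) flavan units, and pH 3 keeps ring A too weakly nucleophilic to compete; closest known reaction types are the oxidation of pyrogallol-type tea catechins to their quinone dimers by CuCl2 or polyphenol oxidase and anodic phenol–phenol dehydrodimerisation.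

Step 2
Reactants: 4 dehydrotheasinensin C (hydrated hemiketal form)
Product: 5 theasinensin C
Conditions: Na2S2O4 (3 equiv), 0.2 M NaOAc/AcOH (pH 5), H2O, Ar, 0 → 20 °C, 1 h; Sephadex LH-20
Reagents that add atoms: none
Why: Quinone-type two-electron reduction by dithionite, followed by loss of water, hemiketal opening and keto–enol tautomerisation, re-aromatises ring B'; no stereocentre is made, the sp3 C2' centre of 4 becomes sp2 and its configuration is passed to the tetra-ortho-substituted biaryl axis (central-to-axial chirality transfer), expected to give the (R)-atropisomer, while pH 5 and ≤ 20 °C leave C2 and C3 of both flavan units untouched.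

## Compound list

1 | (–)-epigallocatechin, (2R,3R)-2-(3,4,5-trihydroxyphenyl)chromane-3,5,7-triol, bought | Oc1cc(O)c2c(c1)O[C@H](c1cc(O)c(O)c(O)c1)[C@H](O)C2 | starting material

2 | epigallocatechin ortho-quinone: 1 with ring B oxidised to the 3-hydroxy-1,2-benzoquinone (C4'=O, C5'=O, C3'–OH); flavan centres unchanged | Oc1cc(O)c2c(c1)O[C@H](C1=CC(=O)C(=O)C(O)=C1)[C@H](O)C2 | intermediate

3 | dehydrotheasinensin C keto form: one epigallocatechin unit with intact pyrogallol ring B, bonded through its C2' to the sp3 C2' (CH) of a second unit whose ring B' is a cyclohex-5-ene-1,2,3-trione (C3', C4', C5' carbonyls; C6'=C1' alkene); flavan centres (2R,3R) in both units; C2' of ring B' formed as one configuration, left open in the SMILES | Oc1cc(O)c2c(c1)O[C@H](c1cc(O)c(O)c(O)c1C1C(=O)C(=O)C(=O)C=C1[C@H]4Oc5cc(O)cc(O)c5C[C@H]4O)[C@H](O)C2 | intermediate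

4 | dehydrotheasinensin C, hydrated hemiketal form: as 3, but the C3' carbonyl is a hemiketal closed by the 3'-OH of the aromatic ring B (cis-fused dihydrobenzofuran) and the C4' carbonyl is a gem-diol; C5' ketone and C6'=C1' alkene remain; flavan centres (2R,3R) in both units; the two cis ring-fusion centres are left open in the SMILES | Oc1cc(O)c2c(c1)O[C@H](c1cc(O)c(O)c3c1C1C([C@H]4Oc5cc(O)cc(O)c5C[C@H]4O)=CC(=O)C(O)(O)C1(O)O3)[C@H](O)C2 | intermediate

5 | theasinensin C: two (2R,3R)-epigallocatechin units joined C2'–C2' between their pyrogallol B rings, (R)-axis (not encodable in the SMILES) | Oc1cc(O)c2c(c1)O[C@H](c1cc(O)c(O)c(O)c1-c1c([C@H]3Oc4cc(O)cc(O)c4C[C@H]3O)cc(O)c(O)c1O)[C@H](O)C2 | target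

## Step count and risks

Total step count: 2. Longest linear sequence: 2.

Steps most likely to fail (the route has only two steps, so both are ranked and there is no third):

First, step 1, the proposed new step. Risks are fouling of the carbon anode by polyphenol films, attack of ring A on quinone 2 giving oligomers, over-oxidation of 4, and incomplete facial selectivity in the coupling. The fallback uses known chemistry and replaces the electrode by a dissolved, chelating metal oxidant. It sets out from 1: treatment with CuCl2 (about 2–3 equiv per 1) in water at 20 °C, the established oxidation for pyrogallol-type tea catechins, in which divalent copper binds the pyrogallol and oxidises it in solution to 2, which dimerises through 3; monovalent copper chloride is left behind. After the same acidic Diaion HP-20 isolation it comes back to the route at 4. It makes no compound outside the list (none F0).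

Second, step 2. Risks are addition of bisulfite to the enone of 4, and decomposition or redox dismutation of 4 during isolation and handling, which would also give the (S)-atropisomer and over-oxidised products. The fallback drops both the isolation and the chemical reductant. It sets out from 4 taken as the crude anolyte of step 1: the cell polarity is reversed so that the carbon felt becomes the cathode, held at about −0.30 V vs Ag/AgCl at pH 3 and 5 °C until 2 F per mol of 4 have passed. The keto form in equilibrium with the hydrate is reduced at the electrode and aromatises as in step 2, and the fallback comes back to the route at 5. It makes no compound outside the list (none F0).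

## Further compounds

F0 | step 1 | none | none
F0 | step 2 | none | none
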